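**Cold runs.** Temperature comes first. Saturday's run at −5 °C kept 50.8 % of its starting material after 40.0 min, a first-order constant of 0.0169 min⁻¹. Tuesday's run had less first nucleophile and half the protic impurity, yet it gives 0.0170 min⁻¹, the same within scatter. Both settings moved together, so cancelling effects stay open. The working view is a rate-limiting first step of the starting material, blind to both.

the same everywhere: starting material 0.30 M

|  | first nucleophile | second nucleophile | protic impurity | temperature | remark | time |
|---|---|---|---|---|---|---|
| Saturday's | 3.5 equiv | 0.80 equiv | 0.015 M | −5 °C | run made earlier |  |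
| Monday's | 5.5 equiv | 0.80 equiv | 0.015 M | 10 °C | run made earlier |  |
| Tuesday's | 2.5 equiv | 0.80 equiv | 0.0075 M | −5 °C | run made earlier |  |
| elm | 2.50 equiv | 0.800 equiv | 0.0150 M |  | at 20 °C until 5.0 min, from then on at 0 °C | 10 min |
| oak | 2.50 equiv | 0.800 equiv | 0.0150 M | 20 °C |  | 10 min |
| cedar | 2.50 equiv | 0.800 equiv | 0.0150 M | 0 °C |  | 10 min |

| run | time / min | target / % | starting material / % |
|---|---|---|---|
| Saturday's | 3.00 | 4.4 | 95.3 |
| Saturday's | 10.0 | 14.4 | 84.8 |
| Saturday's | 20.0 | 28.9 | 71.2 |
| Saturday's | 30.0 | 38.5 | 60.1 |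
| Saturday's | 40.0 | 48.6 | 50.8 |
| Monday's | 4.00 | 39.0 | 60.1 |
| Monday's | 8.00 | 62.2 | 35.9 |
| Monday's | 12.0 | 77.7 | 21.3 |
| Monday's | 15.0 | 84.3 | 15.1 |
| Monday's | 20.0 | 90.8 | 7.9 |
| Tuesday's | 3.00 | 4.4 | 95.1 |
| Tuesday's | 10.0 | 14.7 | 84.3 |
| Tuesday's | 20.0 | 27.4 | 71.7 |
| Tuesday's | 30.0 | 38.8 | 60.5 |
| Tuesday's | 40.0 | 47.3 | 50.6 |

(readings scatter by 0.5 percentage points)



* the flask with the highest amount of target, in percent of the starting material charged ("all alike" if they lie within 1.5 percentage points) (elm / oak / cedar / all alike)
* final target, as a percentage of the starting material charged, in elm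
* final target, as a percentage of the starting material charged, in oak
* final target, as a percentage of the starting material charged, in cedar

**Warm run.** Monday's run at 10 °C gives 0.127 min⁻¹, with more first nucleophile as well. Read as temperature, the two constants give an Arrhenius slope of 10200 K. That means 0.0340 min⁻¹ at 0 °C and 0.433 min⁻¹ at 20 °C.

**Lifetime count.** Elm spends 5.0 min at 20 °C and the rest at 0 °C, and its two stretches add to 2.34. Constant times time, summed along the flask, is the lifetime count. Oak reaches 4.33 and cedar 0.340. Under first-order loss, the fraction of starting material left is e to the minus count: 9.63 % in elm, 1.32 % in oak, 71.2 % in cedar. In elm the warm stretch counts 2.17 against 0.170 for the cold one.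

**One number?** The count reads starting material, not target. Monday's last readings leave 1.3 percentage points of the charge in neither peak, against a scatter of 0.5 points per reading. Target follows the count as far as that gap stays small.

**The forecast.** It holds that “conversion is essentially the yield”. It names oak, with elm at 89.5 % (70 % to 93 %), oak at 97.7 % (80 % to 99.5 %) and cedar at 28.5 % (18 % to 32 %).

**Result.** Oak gives 95.4 %, elm 87.4 %, cedar 27.6 %.

    starting material → intermediate (k = 0.00731 s⁻¹, Ea = 85.0 kJ mol⁻¹)
    first nucleophile + intermediate → target (k = 2.20 L mol⁻¹ s⁻¹, Ea = 44.0 kJ mol⁻¹)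
    second nucleophile + intermediate → other capture product (k = 0.510 L mol⁻¹ s⁻¹, Ea = 47.0 kJ mol⁻¹)
    2 second nucleophile → self-condensation product (k = 0.0411 L mol⁻¹ s⁻¹, Ea = 69.0 kJ mol⁻¹)
    first nucleophile + protic impurity → quenched reagent (k = 0.217 L mol⁻¹ s⁻¹, Ea = 52.0 kJ mol⁻¹)
    (constants at 20 °C)

Elm keeps 9.40 % of its starting material at 10.0 min, where the count said 9.63 %. Cedar, left to 100 min, counts 3.40 and keeps 3.29 %, where the count said 3.35 %. In elm, half of the making of target up to 10.0 min is done by 1.41 min, earlier than the change at 5.0 min. Elm's target stands at 85.6 % at that change and at 87.4 % at 10.0 min.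

The numbers in the tables stem from a simulated flask with made-up constants; noise was put on by code.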